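**Retrosynthetic overview**
- Feature: α-onocerin is C2-symmetric. Its two rings B (C5–C10 and C13–C18, onocerane locants) are joined through C9–C11–C12–C13, and each holds a methyl-bearing quaternary carbon (C10, C18) between the ethylene-bearing carbon and the ring-fusion carbon. This is the pattern of a bibenzyl whose ipso carbons carry carboxamides flanked by OMe and the CH2CH2 arm. Below, both halves are described with the locants C1–C10 of the first half.
- Late stage: C8=CH2 from a C8 ketone (Wittig), the ketone from hydroboration of C8=C9; 3β-OH from the C3 ketone; 4,4-dimethyl and 5α-H from reductive methylation of a 4-methyl-Δ4-3-ketone.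
- Rings A: aldol closure C4–C5 of 1,5-diketones. C1 is the former carboxamide carbon, C2–C4 come from a 2-oxobutyl phosphonate, and the C5 ketone is the unmasked enol ether.
- C10/C18: twofold auxiliary-controlled Birch reductive methylation of a bibenzyl bis-amide, itself made by oxidative dimerization of a laterally lithiated 2-methoxy-6-methylbenzamide.
- Ring order: both rings B are present from the start as arenes and are dearomatized in step 3; both rings A close together in step 9.

Key step: step 3

Remark (assumption on the chemistry): the (S)-auxiliary is taken to steer iodomethane to the face that gives the R configuration at both new quaternary carbons (enolate oxygen on the side of the alkyl-bearing ortho carbon, lithium chelated by the side-chain ether, attack opposite the chelate). If the sense proved opposite, the same steps would be run with the (R)-auxiliary.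

**Route**

Step 1
Reactants: 1 2-methoxy-6-methylbenzoic acid; 2 (S)-2-(methoxymethyl)pyrrolidine
Product: 4 (S)-(2-methoxy-6-methylphenyl)[2-(methoxymethyl)pyrrolidin-1-yl]methanone, via 2-methoxy-6-methylbenzoyl chloride 3 (not isolated)
Conditions: (COCl)2, DMF (cat.), CH2Cl2, 0 °C → rt; evaporate; then 2, Et3N, CH2Cl2, 0 °C → rt
Reagents that add atoms: (S)-2-(methoxymethyl)pyrrolidine (compound 2), COC[C@@H]1CCCN1
Why: N-acylation through the acid chloride, which is the reliable way to couple a 2,6-disubstituted benzoic acid with a secondary amine; the auxiliary stereocentre is not touched.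

Step 2
Reactants: 4 (two molecules)
Product: 6 1,2-bis{3-methoxy-2-[(S)-2-(methoxymethyl)pyrrolidine-1-carbonyl]phenyl}ethane, via laterally lithiated amide 5 (not isolated)
Conditions: s-BuLi, TMEDA, THF, −78 °C; then CuCl2 (anhydrous), −78 °C → rt
Reagents that add atoms: none
Why: Amide-directed lateral lithiation of the ortho methyl group (both ring positions ortho to the amide are blocked) followed by oxidative homocoupling of the benzylic organolithium on divalent copper should form the C11–C12 bond.

Step 3
Reactants: 6 the bibenzyl bis-amide; 7 iodomethane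
Product: 9 1,2-bis{(6R)-5-methoxy-6-methyl-6-[(S)-2-(methoxymethyl)pyrrolidine-1-carbonyl]cyclohexa-1,4-dien-1-yl}ethane, via dilithium bis(amide enolate) 8 (not isolated)
Conditions: Li (4.4 equiv), NH3/THF, t-BuOH (2.0 equiv), −78 °C; piperylene; MeI (excess), −78 °C; solid NH4Cl, evaporate NH3
Reagents that add atoms: iodomethane (compound 7), CI
Why: Proposed new method: each arene accepts two electrons from lithium and is protonated once by t-BuOH at the ring carbon para to the carboxamide (future C7 and C15), which leaves a cross-conjugated lithium amide enolate in each ring, and iodomethane then alkylates the ipso carbons to form the C10–CH3 and C18–CH3 bonds of a bis-1,4-diene. The closest known reaction type is the auxiliary-controlled Birch reduction–alkylation of single benzamides of this prolinol methyl ether that carry one ortho substituent (2-methoxy or 2-alkyl); new here is its use on a 2,6-disubstituted ring and twice in one molecule. No ring is closed. The two new stereocentres (C10 and C18, both R in 9) are set by the auxiliary: lithium bridges the enolate oxygen and the side-chain ether oxygen and iodomethane enters from the enolate face opposite this chelate, while the methoxy group (which keeps away from the enolate oxygen) and the ortho alkyl arm (which keeps away from the pyrrolidine) favour the same enolate geometry, so both single-substituent models point to one face. The step needs regioselectivity (ipso/para reduction with the OMe kept), secured because carboxamide, methoxy and alkyl groups all direct protonation to the same carbon and only one equivalent of t-BuOH per ring is present at −78 °C, and it needs facial selectivity, helped by the two alkylations being independent so that a wrong-face event ends in a separable diastereomer and not in the enantiomer. The saturated C11–C12 link insulates the rings, so the second reduction should not be disturbed by the first enolate.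

Step 4
Reactants: 9
Product: 10 1,2-bis[(6S)-6-(hydroxymethyl)-5-methoxy-6-methylcyclohexa-1,4-dien-1-yl]ethane (same spatial arrangement as 9; the descriptor changes with the substituent ranking)
Conditions: LiNH2BH3 (from BH3·NH3 and n-BuLi, THF, 0 °C), THF, 0 → 40 °C; aq. NaOH work-up
Reagents that add atoms: none
Why: Reduction of a tertiary amide to the primary alcohol with lithium amidotrihydroborate, a small and strongly nucleophilic hydride known to reduce α-quaternary tertiary amides with C–N cleavage; enol ethers and alkenes are inert to it and the auxiliary is released for recovery.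

Step 5
Reactants: 10
Product: 11 1,2-bis[(6R)-6-formyl-5-methoxy-6-methylcyclohexa-1,4-dien-1-yl]ethane
Conditions: (n-Pr4N)RuO4 (cat.), NMO, 4 Å MS, CH2Cl2, rt; used at once
Reagents that add atoms: none
Why: Ley–Griffith oxidation of the neopentyl primary alcohols under neutral conditions keeps the acid-labile enol ethers, and the aldehydes cannot epimerize because their α-carbon is quaternary.

Step 6
Reactants: 11; 12 dimethyl (2-oxobutyl)phosphonate
Product: 13 1,2-bis{(6R)-5-methoxy-6-methyl-6-[(E)-3-oxopent-1-en-1-yl]cyclohexa-1,4-dien-1-yl}ethane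
Conditions: 12, NaH, THF, 0 °C; then 11, 0 °C → rt
Reagents that add atoms: dimethyl (2-oxobutyl)phosphonate (compound 12), CCC(=O)CP(=O)(OC)OC
Why: Horner–Wadsworth–Emmons olefination of the non-enolizable aldehydes with the stabilized phosphonate anion should give the E-enones and brings in C2, C3, C4 and one C4 methyl group.

Step 7
Reactants: 13
Product: 14 1,2-bis[(6R)-5-methoxy-6-methyl-6-(3-oxopentyl)cyclohexa-1,4-dien-1-yl]ethane
Conditions: H2 (1 atm), RhCl(PPh3)3 (cat.), benzene, rt
Reagents that add atoms: none
Why: Homogeneous hydrogenation with RhCl(PPh3)3 reduces the disubstituted enone C1=C2 bond much faster than the trisubstituted C8=C9 alkene and the trisubstituted enol ether.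

Step 8
Reactants: 14
Product: 15 1,2-bis[(6R)-6-methyl-5-oxo-6-(3-oxopentyl)cyclohex-1-en-1-yl]ethane
Conditions: 1 M HCl, THF, rt
Reagents that add atoms: water, O
Why: Acid-catalysed enol ether hydrolysis unmasks the C5 ketones, and the C8=C9 alkene cannot move into conjugation because C10 is quaternary.

Step 9
Reactants: 15
Product: 16 1,2-bis[(8aR)-5,8a-dimethyl-6-oxo-3,4,6,7,8,8a-hexahydronaphthalen-1-yl]ethane (each half: 3-oxo, C4=C5, 4-CH3, 10β-CH3, C8=C9)
Conditions: KOH, MeOH, 60 °C
Reagents that add atoms: none
Why: Intramolecular aldol condensation (the ring-closing half of a Robinson annulation, 6-(enolendo)-exo-trig): the C4 enolate of each ethyl ketone adds to the C5 ketone and dehydration gives the conjugated enone, while the bridged aldol alternative is reversible and cannot dehydrate.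

Step 10
Reactants: 16; 7 iodomethane
Product: 18 26,27-dinor-8,14-secogammacera-8,13-diene-3,21-dione (each half: 3-oxo, 4,4-dimethyl, 5α-H, 10β-CH3, C8=C9), via dilithium bis(enolate) 17 (not isolated)
Conditions: Li, NH3/THF, t-BuOH (2.0 equiv), −78 °C; isoprene; MeI (excess), −78 → −33 °C; NH4Cl
Reagents that add atoms: iodomethane (compound 7), CI
Why: Stork reductive alkylation: dissolving-metal reduction of each enone is followed by axial protonation at C5 opposite the C10 methyl group (trans ring fusion, 5α-H), and the regiodefined C3–C4 lithium enolate is methylated at C4; the isolated C8=C9 alkene is not reduced.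

Step 11
Reactants: 18
Product: 19 the bis(3β-alcohol) of 18 (each half: 3β-OH, 4,4-dimethyl, 5α-H, 10β-CH3, C8=C9)
Conditions: NaBH4, MeOH/THF, 0 °C
Reagents that add atoms: none
Why: Borohydride reduction in which hydride attacks C3 axially from the α face, away from the axial 4β- and 10β-methyl groups, should give the equatorial 3β-alcohol (3S).

Step 12
Reactants: 19
Product: 20 the bis(tert-butyldimethylsilyl) ether of 19
Conditions: TBSOTf, 2,6-lutidine, CH2Cl2, 0 °C → rt
Reagents that add atoms: tert-butyldimethylsilyl trifluoromethanesulfonate, CC(C)(C)[Si](C)(C)OS(=O)(=O)C(F)(F)F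
Why: Silylation of the hindered secondary alcohol with the silyl triflate keeps C3–OH apart from the C8 alcohol that is oxidized later.

Step 13
Reactants: 20
Product: 22 the bis(8α-alcohol) (each half: 3β-OTBS, 5α-H, 8α-OH, 9α-H, 10β-CH3), via bis(C8 borane) 21 (not isolated)
Conditions: BH3·THF, THF, 0 °C → rt; then NaOH, H2O2, 0 °C → rt
Reagents that add atoms: hydrogen peroxide, OO
Why: Brown hydroboration–oxidation: syn addition of H–B from the α face, opposite the axial C10 methyl group, places boron on the less substituted C8 and hydrogen on C9 (9α-H, C11 equatorial), and oxidation proceeds with retention.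

Step 14
Reactants: 22
Product: 23 the bis(8-ketone) (each half: 3β-OTBS, 5α-H, 8-oxo, 9α-H, 10β-CH3)
Conditions: (n-Pr4N)RuO4 (cat.), NMO, 4 Å MS, CH2Cl2, rt; then K2CO3, MeOH, rt
Reagents that add atoms: none
Why: Ley–Griffith oxidation gives the C8 ketones, and brief base equilibration brings any 9-epimer to the favoured isomer with the C11 arm equatorial (9α-H).

Step 15
Reactants: 23
Product: 24 α-onocerin bis(tert-butyldimethylsilyl) ether
Conditions: Ph3PCH3Br, KOt-Bu, toluene, 90 °C
Reagents that add atoms: methyltriphenylphosphonium bromide, C[P+](c1ccccc1)(c1ccccc1)c1ccccc1.[Br-]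
Why: Wittig methylenation of the hindered ketones with the salt-free ylide at raised temperature; C9 already holds its thermodynamically preferred configuration, so enolization under the basic conditions does no harm.

Step 16
Reactants: 24
Product: 25 α-onocerin
Conditions: Bu4NF, THF, 60 °C
Reagents that add atoms: none
Why: Fluoride-mediated cleavage of the silyl ethers under non-acidic conditions leaves the exocyclic alkenes in place.

**Compound list**
1 | 2-methoxy-6-methylbenzoic acid | COc1cccc(C)c1C(=O)O | starting material
2 | (S)-2-(methoxymethyl)pyrrolidine | COC[C@@H]1CCCN1 | starting material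
3 | 2-methoxy-6-methylbenzoyl chloride (not isolated) | COc1cccc(C)c1C(Cl)=O | intermediate
4 | (S)-(2-methoxy-6-methylphenyl)[2-(methoxymethyl)pyrrolidin-1-yl]methanone | COC[C@@H]1CCCN1C(=O)c1c(C)cccc1OC | intermediate
5 | laterally lithiated amide, [2-(lithiomethyl)-6-methoxyphenyl][(S)-2-(methoxymethyl)pyrrolidin-1-yl]methanone (not isolated) | [Li]Cc1cccc(OC)c1C(=O)N1CCC[C@H]1COC | intermediate
6 | 1,2-bis{3-methoxy-2-[(S)-2-(methoxymethyl)pyrrolidine-1-carbonyl]phenyl}ethane (key-step precursor) | COC[C@@H]1CCCN1C(=O)c1c(OC)cccc1CCc1cccc(OC)c1C(=O)N1CCC[C@H]1COC | intermediate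
7 | iodomethane | CI | starting material
8 | dilithium bis(amide enolate) of doubly reduced 6 (not isolated) | COC[C@@H]1CCCN1C(O[Li])=C1C(OC)=CCC=C1CCC1=CCC=C(OC)C1=C(O[Li])N1CCC[C@H]1COC | intermediate
9 | 1,2-bis{(6R)-5-methoxy-6-methyl-6-[(S)-2-(methoxymethyl)pyrrolidine-1-carbonyl]cyclohexa-1,4-dien-1-yl}ethane (key-step product) | C[C@]1(C(=O)N2CCC[C@H]2COC)C(OC)=CCC=C1CCC1=CCC=C(OC)[C@]1(C)C(=O)N1CCC[C@H]1COC | intermediate
10 | 1,2-bis[(6S)-6-(hydroxymethyl)-5-methoxy-6-methylcyclohexa-1,4-dien-1-yl]ethane | C[C@]1(CO)C(OC)=CCC=C1CCC1=CCC=C(OC)[C@]1(C)CO | intermediate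
11 | 1,2-bis[(6R)-6-formyl-5-methoxy-6-methylcyclohexa-1,4-dien-1-yl]ethane | C[C@]1(C=O)C(OC)=CCC=C1CCC1=CCC=C(OC)[C@]1(C)C=O | intermediate
12 | dimethyl (2-oxobutyl)phosphonate | CCC(=O)CP(=O)(OC)OC | starting material
13 | 1,2-bis{(6R)-5-methoxy-6-methyl-6-[(E)-3-oxopent-1-en-1-yl]cyclohexa-1,4-dien-1-yl}ethane | C[C@]1(/C=C/C(=O)CC)C(OC)=CCC=C1CCC1=CCC=C(OC)[C@]1(C)/C=C/C(=O)CC | intermediate
14 | 1,2-bis[(6R)-5-methoxy-6-methyl-6-(3-oxopentyl)cyclohexa-1,4-dien-1-yl]ethane | C[C@]1(CCC(=O)CC)C(OC)=CCC=C1CCC1=CCC=C(OC)[C@]1(C)CCC(=O)CC | intermediate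
15 | 1,2-bis[(6R)-6-methyl-5-oxo-6-(3-oxopentyl)cyclohex-1-en-1-yl]ethane | C[C@]1(CCC(=O)CC)C(=O)CCC=C1CCC1=CCCC(=O)[C@]1(C)CCC(=O)CC | intermediate
16 | 1,2-bis[(8aR)-5,8a-dimethyl-6-oxo-3,4,6,7,8,8a-hexahydronaphthalen-1-yl]ethane | C1(=CCCC2=C(C)C(=O)CC[C@]12C)CCC1=CCCC2=C(C)C(=O)CC[C@]12C | intermediate
17 | dilithium bis(enolate), each half C3(OLi)=C4, 5α-H (not isolated) | C1(=CCC[C@H]2C(C)=C(O[Li])CC[C@]12C)CCC1=CCC[C@H]2C(C)=C(O[Li])CC[C@]12C | intermediate
18 | 26,27-dinor-8,14-secogammacera-8,13-diene-3,21-dione (each half 5α-H, 10β-CH3) | C1(=CCC[C@H]2C(C)(C)C(=O)CC[C@]12C)CCC1=CCC[C@H]2C(C)(C)C(=O)CC[C@]12C | intermediate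
19 | bis(3β-alcohol) of 18 | C1(=CCC[C@H]2C(C)(C)[C@@H](O)CC[C@]12C)CCC1=CCC[C@H]2C(C)(C)[C@@H](O)CC[C@]12C | intermediate
20 | bis(tert-butyldimethylsilyl) ether of 19 | C1(=CCC[C@H]2C(C)(C)[C@@H](O[Si](C)(C)C(C)(C)C)CC[C@]12C)CCC1=CCC[C@H]2C(C)(C)[C@@H](O[Si](C)(C)C(C)(C)C)CC[C@]12C | intermediate
21 | bis(C8 borane), each half 8α-BH2, 9α-H (not isolated) | B[C@@H]1CC[C@H]2C(C)(C)[C@@H](O[Si](C)(C)C(C)(C)C)CC[C@]2(C)[C@H]1CC[C@H]1[C@H](B)CC[C@H]2C(C)(C)[C@@H](O[Si](C)(C)C(C)(C)C)CC[C@]12C | intermediate
22 | bis(8α-alcohol), each half 3β-OTBS, 8α-OH, 9α-H | O[C@@H]1CC[C@H]2C(C)(C)[C@@H](O[Si](C)(C)C(C)(C)C)CC[C@]2(C)[C@H]1CC[C@H]1[C@H](O)CC[C@H]2C(C)(C)[C@@H](O[Si](C)(C)C(C)(C)C)CC[C@]12C | intermediate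
23 | bis(8-ketone), each half 3β-OTBS, 8-oxo, 9α-H | O=C1CC[C@H]2C(C)(C)[C@@H](O[Si](C)(C)C(C)(C)C)CC[C@]2(C)[C@H]1CC[C@H]1C(=O)CC[C@H]2C(C)(C)[C@@H](O[Si](C)(C)C(C)(C)C)CC[C@]12C | intermediate
24 | α-onocerin bis(tert-butyldimethylsilyl) ether | C=C1CC[C@H]2C(C)(C)[C@@H](O[Si](C)(C)C(C)(C)C)CC[C@]2(C)[C@H]1CC[C@H]1C(=C)CC[C@H]2C(C)(C)[C@@H](O[Si](C)(C)C(C)(C)C)CC[C@]12C | intermediate
25 | α-onocerin | C=C1CC[C@H]2C(C)(C)[C@@H](O)CC[C@]2(C)[C@H]1CC[C@H]1C(=C)CC[C@H]2C(C)(C)[C@@H](O)CC[C@]12C | target

**Count and risks**
Total step count: 16. Longest linear sequence: 16 steps (from 1).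

Steps most likely to fail:

1. Step 3 (Proposed new method). The twofold reduction may lose methoxy groups by reductive cleavage. The crowded tetrasubstituted enolates may be protonated instead of methylated. Facial selectivity may be poor if the 2,6-disubstituted enolate does not hold one geometry; the slowly rotating aryl–carbonyl axes of 6 add to this uncertainty. Fallback: the auxiliary is given up and the quaternary carbons are set without stereocontrol by the known Birch reduction–alkylation of 2-methoxybenzoate esters, followed by resolution. It sets out from 1 and comes back at 10, so step 4 is passed by as well. Esterification of 1 with iodomethane 7 and K2CO3 in DMF would give methyl 2-methoxy-6-methylbenzoate F1. Lateral lithiation with LiN(i-Pr)2 in THF at −78 °C and oxidative coupling with CuCl2 would give dimethyl 2,2'-(ethane-1,2-diyl)bis(6-methoxybenzoate) F2. K in NH3/THF with one equivalent of t-BuOH per ring at −78 °C and then MeI would give dimethyl 2,2'-(ethane-1,2-diyl)bis(6-methoxy-1-methylcyclohexa-2,5-diene-1-carboxylate) F3 as racemate plus meso form. LiAlH4 in THF would give the stereoisomeric diol mixture F4. The racemic pair would be separated from the meso isomer by chromatography and resolved on a chiral stationary phase to give 10.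

2. Step 4. Hydride delivery to carboxamides flanked by a quaternary carbon and two substituted sp2 carbons may stall at one or both ends, or the hemiaminal may lose oxygen instead of nitrogen and give the amine. Fallback: partial reduction in place of exhaustive reduction and reoxidation. It sets out from 9 and comes back at 11. Cp2Zr(H)Cl in THF at rt would take each carboxamide through the zirconium-bound hemiaminal to the aldehyde and release 2 on work-up, so step 5 is passed by and no new compound is made (F0).

3. Step 10. Proton exchange between product ketone and enolate in ammonia may give under- and over-methylated material at either end, and protonation at C5 may not be fully trans-selective. Fallback: the gem-dimethyl group is built by cyclopropanation instead of enolate alkylation. It sets out from 16 and comes back at 18. Li/NH3/t-BuOH reduction as before, removal of ammonia and trapping of enolate 17 with Me3SiCl/Et3N in THF would give the bis(trimethylsilyl enol ether) F5. Simmons–Smith cyclopropanation (Et2Zn, CH2I2, CH2Cl2) of the electron-rich enol ether double bonds would give the bis(siloxycyclopropane) F6. Aqueous HCl in THF would open each cyclopropanol at the C3–CH2 bond to the 4,4-dimethyl-3-ketone 18.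

**Further compounds**
F1 | step 3 | methyl 2-methoxy-6-methylbenzoate | COc1cccc(C)c1C(=O)OC
F2 | step 3 | dimethyl 2,2'-(ethane-1,2-diyl)bis(6-methoxybenzoate) | COC(=O)c1c(OC)cccc1CCc1cccc(OC)c1C(=O)OC
F3 | step 3 | dimethyl 2,2'-(ethane-1,2-diyl)bis(6-methoxy-1-methylcyclohexa-2,5-diene-1-carboxylate), racemate plus meso form | COC(=O)C1(C)C(OC)=CCC=C1CCC1=CCC=C(OC)C1(C)C(=O)OC
F4 | step 3 | 1,2-bis[6-(hydroxymethyl)-5-methoxy-6-methylcyclohexa-1,4-dien-1-yl]ethane, stereoisomer mixture | CC1(CO)C(OC)=CCC=C1CCC1=CCC=C(OC)C1(C)CO
F0 | step 4 | none | none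
F5 | step 10 | bis(trimethylsilyl enol ether) of the reduced bis-enone, each half C3(OSiMe3)=C4, 5α-H | C1(=CCC[C@H]2C(C)=C(O[Si](C)(C)C)CC[C@]12C)CCC1=CCC[C@H]2C(C)=C(O[Si](C)(C)C)CC[C@]12C
F6 | step 10 | bis(siloxycyclopropane), each half with CH2 bridging C3 and C4 (configuration at C3 and C4 not fixed) | C1(=CCC[C@H]2C3(C)CC3(O[Si](C)(C)C)CC[C@]12C)CCC1=CCC[C@H]2C3(C)CC3(O[Si](C)(C)C)CC[C@]12C
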